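**Retrosynthetic overview**

1. The target is traced back to the trans-fused hydrindenone ester 17 by removing the fluoride-labile ester and replacing the C3 methyl group by a C3 ketone (enol triflate/methyl cross-coupling in the forward sense); the ketone is a temporary activating group and handle.
2. 17 is opened to the acyclic (E)-4-oxo-2-enoate 16 by an intramolecular Diels–Alder disconnection of the ring-fusion bond C3a–C7a together with C4–C5. Both rings form in this one step; no ring exists before it and none is made after it.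
3. Enabling feature: the six-membered ring C3a–C4–C5–C6=C7–C7a is a cyclohexene (Diels–Alder retron: the C6=C7 alkene with the opposite ring bonds C4–C5 and C3a–C7a), and the five-membered-ring atoms C3–C2–C1 are a three-atom tether from dienophile carbon C3a to diene terminus C7a. C1 is the only stereocentre of the precursor.
4. 16 comes from oxidation of allylic alcohol 15, which is made by Nozaki–Hiyama–Kishi union of tetraenal 11 with iodoacrylate 14.
5. 11 comes from (R)-β-methyl-γ-butyrolactone (the C1 stereocentre) by Weinreb opening, three formyl-ylide Wittig homologations and a benzylphosphonate olefination.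

Key step: step 10

Remark: locants C1 to C7a are those of the 1H-indene core of the target (C1 = CHMe of the five-membered ring, C3 = its methyl-bearing alkene carbon, C3a/C7a = ring fusion, C4 = carboxyl carbon's ring atom, C5 = dienyl-bearing ring atom); lactone 1 and iodoacid 12 are assumed to be purchasable in the stated form.

**Route**

Step 1
Reactants: 1 (R)-4-methyldihydrofuran-2(3H)-one; 2 N,O-dimethylhydroxylamine hydrochloride
Product: 3 (3R)-4-hydroxy-N-methoxy-N,3-dimethylbutanamide
Conditions: AlMe3, CH2Cl2, 0 °C to rt; aq. potassium sodium tartrate work-up; used directly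
Reagents that add atoms: none
Why: Weinreb aminolysis of the γ-lactone by the aluminium amide made from AlMe3 and 2 opens the ring at the acyl carbon and leaves the chiral-pool stereocentre (future C1) untouched.

Step 2
Reactants: 3 (3R)-4-hydroxy-N-methoxy-N,3-dimethylbutanamide
Product: 4 (3R)-N-methoxy-N,3-dimethyl-4-oxobutanamide
Conditions: Dess–Martin periodinane, NaHCO3, CH2Cl2, 0 °C to rt; crude aldehyde used at once
Reagents that add atoms: none
Why: Buffered Dess–Martin oxidation of the primary alcohol should give the α-branched aldehyde without base-mediated epimerisation, and the Weinreb amide is inert.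

Step 3
Reactants: 4 (3R)-N-methoxy-N,3-dimethyl-4-oxobutanamide; 5 2-(triphenylphosphoranylidene)propanal
Product: 6 (3R,4E)-N-methoxy-N,3,5-trimethyl-6-oxohex-4-enamide
Conditions: PhMe, 80 °C
Reagents that add atoms: none
Why: Wittig olefination with the stabilised formyl ylide is E-selective and gives the 2-methyl enal directly, and the conjugated product is much less electrophilic than the saturated aldehyde and should not react on.

Step 4
Reactants: 6 (3R,4E)-N-methoxy-N,3,5-trimethyl-6-oxohex-4-enamide; 5 2-(triphenylphosphoranylidene)propanal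
Product: 7 (3R,4E,6E)-N-methoxy-N,3,5,7-tetramethyl-8-oxoocta-4,6-dienamide
Conditions: PhMe, 100 °C
Reagents that add atoms: none
Why: A second Wittig homologation with the same stabilised ylide at higher temperature extends the enal to the E,E-dienal.

Step 5
Reactants: 7 (3R,4E,6E)-N-methoxy-N,3,5,7-tetramethyl-8-oxoocta-4,6-dienamide; 5 2-(triphenylphosphoranylidene)propanal
Product: 8 (3R,4E,6E,8E)-N-methoxy-N,3,5,7,9-pentamethyl-10-oxodeca-4,6,8-trienamide
Conditions: PhMe, 110 °C
Reagents that add atoms: none
Why: A third E-selective Wittig homologation with the stabilised ylide completes the three methyl-branched alkenes of the chain.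

Step 6
Reactants: 8 (3R,4E,6E,8E)-N-methoxy-N,3,5,7,9-pentamethyl-10-oxodeca-4,6,8-trienamide; 9 diethyl benzylphosphonate
Product: 10 (3R,4E,6E,8E,10E)-N-methoxy-N,3,5,7,9-pentamethyl-11-phenylundeca-4,6,8,10-tetraenamide
Conditions: NaN(SiMe3)2, THF, −78 to 0 °C (aldehyde added to the preformed phosphonate anion)
Reagents that add atoms: none
Why: Horner–Wadsworth–Emmons olefination with the benzylphosphonate anion is E-selective and completes the all-E tetraene, the preformed anion adding to the aldehyde at low temperature faster than it can deprotonate the amide or the remote allylic C–H.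

Step 7
Reactants: 10 (3R,4E,6E,8E,10E)-N-methoxy-N,3,5,7,9-pentamethyl-11-phenylundeca-4,6,8,10-tetraenamide
Product: 11 (3R,4E,6E,8E,10E)-3,5,7,9-tetramethyl-11-phenylundeca-4,6,8,10-tetraenal
Conditions: i-Bu2AlH, THF, −78 °C; aq. potassium sodium tartrate work-up
Reagents that add atoms: none
Why: Hydride reduction of the Weinreb amide stops at the chelated tetrahedral adduct, which releases the aldehyde only on work-up, and the tetraene and the β-stereocentre are not affected.

Step 8
Reactants: 12 (E)-3-iodo-2-methylprop-2-enoic acid; 13 2-(trimethylsilyl)ethanol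
Product: 14 2-(trimethylsilyl)ethyl (E)-3-iodo-2-methylprop-2-enoate
Conditions: DCC, DMAP (cat.), CH2Cl2, 0 °C to rt
Reagents that add atoms: none
Why: Steglich esterification installs an ester that fluoride can later remove without attack at the very hindered carbonyl carbon, and the E iodoalkene is retained.

Step 9
Reactants: 11 (3R,4E,6E,8E,10E)-3,5,7,9-tetramethyl-11-phenylundeca-4,6,8,10-tetraenal; 14 2-(trimethylsilyl)ethyl (E)-3-iodo-2-methylprop-2-enoate
Product: 15 2-(trimethylsilyl)ethyl (2E,4RS,6R,7E,9E,11E,13E)-4-hydroxy-2,6,8,10,12-pentamethyl-14-phenyltetradeca-2,7,9,11,13-pentaenoate (both C4 epimers)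
Conditions: CrCl2 (excess), NiCl2 (cat.), DMSO/THF, rt
Reagents that add atoms: none
Why: In the Nozaki–Hiyama–Kishi coupling the alkenylchromium species adds chemoselectively to the aldehyde with retention of the E geometry and tolerates ester and polyene; the carbinol centre forms without control, which is harmless because it is oxidised in the next step.

Step 10
Reactants: 15 2-(trimethylsilyl)ethyl (2E,4RS,6R,7E,9E,11E,13E)-4-hydroxy-2,6,8,10,12-pentamethyl-14-phenyltetradeca-2,7,9,11,13-pentaenoate
Product: 17 2-(trimethylsilyl)ethyl (1R,3aS,4R,5S,7aS)-1,4,5,7-tetramethyl-5-[(1E,3E)-2-methyl-4-phenylbuta-1,3-dien-1-yl]-3-oxo-2,3,3a,4,5,7a-hexahydro-1H-indene-4-carboxylate, via keto-enoate 16 (not isolated)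
Conditions: Dess–Martin periodinane, NaHCO3, CH2Cl2, 0 °C to rt; filter; then PhMe, BHT (cat.), 25 to 80 °C as required
Reagents that add atoms: none
Why: Buffered Dess–Martin oxidation turns both carbinol epimers of 15 into the single (E)-4-oxo-2-enoate 16, whose electron-poor trisubstituted alkene is tied by a three-atom chain (future C3, C2, C1) to the terminus of an electron-rich (E,E)-2,4-dimethyl-1,3-diene, so that a concerted, asynchronous intramolecular [4+2] cycloaddition forms the ring-fusion bond C3a–C7a together with C4–C5; the closest known reaction type is the intramolecular Diels–Alder reaction of 1,3,8-nonatrienes carrying a terminal ester and an in-chain ketone on the dienophile, which gives trans-fused hydrindanes and hydrindanones. The five-membered ring closes through the tether when C3a meets C7a (the bond common to both rings), and the six-membered ring closes as the [4+2] ring from the four diene carbons and the two alkene carbons. C7a is set relative to the existing C1 centre by A(1,3) strain: the C1–H bond lies in the diene plane facing the C7 methyl group, the tether and the C1 methyl group then sit on opposite faces, and the dienophile adds anti to the C1 methyl group (C1-Me cis to H-7a). C3a and C4 are set relative to each other by the E alkene (suprafacial addition, ester cis to H-3a), C5 by the E geometry of the diene terminus (methyl inside, dienyl chain outside), and the two pairs relative to each other by an endo ester, which gives the trans ring fusion. The selectivity needed is endo for the ester and not for the tether ketone, and it should be secured because only the ester can stay conjugated with the alkene in a transition state that closes a five-membered ring; periselectivity for the proximal diene is secured by the tether length, since the remote dienes could only react through 7- or 9-membered rings.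

Step 11
Reactants: 17 2-(trimethylsilyl)ethyl (1R,3aS,4R,5S,7aS)-1,4,5,7-tetramethyl-5-[(1E,3E)-2-methyl-4-phenylbuta-1,3-dien-1-yl]-3-oxo-2,3,3a,4,5,7a-hexahydro-1H-indene-4-carboxylate
Product: 19 2-(trimethylsilyl)ethyl (1S,3aS,4R,5S,7aS)-1,4,5,7-tetramethyl-5-[(1E,3E)-2-methyl-4-phenylbuta-1,3-dien-1-yl]-3-(trifluoromethylsulfonyloxy)-3a,4,5,7a-tetrahydro-1H-indene-4-carboxylate, via potassium enolate 18 (not isolated)
Conditions: KN(SiMe3)2, THF, −78 °C; then PhNTf2, −78 to 0 °C
Reagents that add atoms: N-phenylbis(trifluoromethanesulfonimide), O=S(=O)(N(c1ccccc1)S(=O)(=O)C(F)(F)F)C(F)(F)F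
Why: Kinetic deprotonation should occur at the C2 methylene and not at the hindered ring-fusion C3a–H next to the quaternary C4, and O-triflation of the enolate fixes the C2=C3 double bond without touching a stereocentre (the descriptor at C1 changes only through ligand priorities).

Step 12
Reactants: 19 2-(trimethylsilyl)ethyl (1S,3aS,4R,5S,7aS)-1,4,5,7-tetramethyl-5-[(1E,3E)-2-methyl-4-phenylbuta-1,3-dien-1-yl]-3-(trifluoromethylsulfonyloxy)-3a,4,5,7a-tetrahydro-1H-indene-4-carboxylate
Product: 20 2-(trimethylsilyl)ethyl (1R,3aR,4R,5S,7aS)-1,3,4,5,7-pentamethyl-5-[(1E,3E)-2-methyl-4-phenylbuta-1,3-dien-1-yl]-3a,4,5,7a-tetrahydro-1H-indene-4-carboxylate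
Conditions: MeZnCl, Pd(PPh3)4 (cat.), THF, 50 °C
Reagents that add atoms: methylzinc chloride, C[Zn]Cl
Why: Negishi cross-coupling of the alkenyl triflate (oxidative addition, transmetalation, reductive elimination) replaces the triflate by methyl without moving the double bond, and the organozinc reagent tolerates the ester.

Step 13
Reactants: 20 2-(trimethylsilyl)ethyl (1R,3aR,4R,5S,7aS)-1,3,4,5,7-pentamethyl-5-[(1E,3E)-2-methyl-4-phenylbuta-1,3-dien-1-yl]-3a,4,5,7a-tetrahydro-1H-indene-4-carboxylate
Product: 21 (1R,3aR,4R,5S,7aS)-1,3,4,5,7-pentamethyl-5-[(1E,3E)-2-methyl-4-phenylbuta-1,3-dien-1-yl]-3a,4,5,7a-tetrahydro-1H-indene-4-carboxylic acid (27-nor-zyggomphic acid B)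
Conditions: Bu4NF, THF, 0 °C to rt; dilute aq. HCl work-up (pH 3)
Reagents that add atoms: none
Why: Fluoride attacks silicon and the ester fragments to carboxylate, ethene and Me3SiF, a cleavage that does not need access to the carbonyl carbon between two quaternary centres and leaves every stereocentre and alkene unchanged.

**Compound list**

1 | (R)-4-methyldihydrofuran-2(3H)-one | O=C1C[C@@H](C)CO1 | starting material
2 | N,O-dimethylhydroxylamine hydrochloride | CNOC.Cl | starting material
3 | (3R)-4-hydroxy-N-methoxy-N,3-dimethylbutanamide | CON(C)C(=O)C[C@@H](C)CO | intermediate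
4 | (3R)-N-methoxy-N,3-dimethyl-4-oxobutanamide | CON(C)C(=O)C[C@@H](C)C=O | intermediate
5 | 2-(triphenylphosphoranylidene)propanal | CC(C=O)=P(c1ccccc1)(c1ccccc1)c1ccccc1 | starting material
6 | (3R,4E)-N-methoxy-N,3,5-trimethyl-6-oxohex-4-enamide | CON(C)C(=O)C[C@@H](C)/C=C(C)/C=O | intermediate
7 | (3R,4E,6E)-N-methoxy-N,3,5,7-tetramethyl-8-oxoocta-4,6-dienamide | CON(C)C(=O)C[C@@H](C)/C=C(C)/C=C(C)/C=O | intermediate
8 | (3R,4E,6E,8E)-N-methoxy-N,3,5,7,9-pentamethyl-10-oxodeca-4,6,8-trienamide | CON(C)C(=O)C[C@@H](C)/C=C(C)/C=C(C)/C=C(C)/C=O | intermediate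
9 | diethyl benzylphosphonate | CCOP(=O)(Cc1ccccc1)OCC | starting material
10 | (3R,4E,6E,8E,10E)-N-methoxy-N,3,5,7,9-pentamethyl-11-phenylundeca-4,6,8,10-tetraenamide | CON(C)C(=O)C[C@@H](C)/C=C(C)/C=C(C)/C=C(C)/C=C/c1ccccc1 | intermediate
11 | (3R,4E,6E,8E,10E)-3,5,7,9-tetramethyl-11-phenylundeca-4,6,8,10-tetraenal | O=CC[C@@H](C)/C=C(C)/C=C(C)/C=C(C)/C=C/c1ccccc1 | intermediate
12 | (E)-3-iodo-2-methylprop-2-enoic acid | OC(=O)/C(C)=C/I | starting material
13 | 2-(trimethylsilyl)ethanol | C[Si](C)(C)CCO | starting material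
14 | 2-(trimethylsilyl)ethyl (E)-3-iodo-2-methylprop-2-enoate | C[Si](C)(C)CCOC(=O)/C(C)=C/I | intermediate
15 | 2-(trimethylsilyl)ethyl (2E,4RS,6R,7E,9E,11E,13E)-4-hydroxy-2,6,8,10,12-pentamethyl-14-phenyltetradeca-2,7,9,11,13-pentaenoate | C[Si](C)(C)CCOC(=O)/C(C)=C/C(O)C[C@@H](C)/C=C(C)/C=C(C)/C=C(C)/C=C/c1ccccc1 | intermediate
16 | 2-(trimethylsilyl)ethyl (2E,6R,7E,9E,11E,13E)-2,6,8,10,12-pentamethyl-4-oxo-14-phenyltetradeca-2,7,9,11,13-pentaenoate | C[Si](C)(C)CCOC(=O)/C(C)=C/C(=O)C[C@@H](C)/C=C(C)/C=C(C)/C=C(C)/C=C/c1ccccc1 | intermediate (not isolated)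
17 | 2-(trimethylsilyl)ethyl (1R,3aS,4R,5S,7aS)-1,4,5,7-tetramethyl-5-[(1E,3E)-2-methyl-4-phenylbuta-1,3-dien-1-yl]-3-oxo-2,3,3a,4,5,7a-hexahydro-1H-indene-4-carboxylate | CC1=C[C@](C)(/C=C(C)/C=C/c2ccccc2)[C@](C)(C(=O)OCC[Si](C)(C)C)[C@H]2C(=O)C[C@@H](C)[C@H]12 | intermediate
18 | potassium (1S,3aS,4R,5S,7aS)-1,4,5,7-tetramethyl-5-[(1E,3E)-2-methyl-4-phenylbuta-1,3-dien-1-yl]-4-{[2-(trimethylsilyl)ethoxy]carbonyl}-3a,4,5,7a-tetrahydro-1H-inden-3-olate | CC1=C[C@](C)(/C=C(C)/C=C/c2ccccc2)[C@](C)(C(=O)OCC[Si](C)(C)C)[C@H]2C([O-])=C[C@@H](C)[C@H]12.[K+] | intermediate (not isolated)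
19 | 2-(trimethylsilyl)ethyl (1S,3aS,4R,5S,7aS)-1,4,5,7-tetramethyl-5-[(1E,3E)-2-methyl-4-phenylbuta-1,3-dien-1-yl]-3-(trifluoromethylsulfonyloxy)-3a,4,5,7a-tetrahydro-1H-indene-4-carboxylate | CC1=C[C@](C)(/C=C(C)/C=C/c2ccccc2)[C@](C)(C(=O)OCC[Si](C)(C)C)[C@H]2C(OS(=O)(=O)C(F)(F)F)=C[C@@H](C)[C@H]12 | intermediate
20 | 2-(trimethylsilyl)ethyl (1R,3aR,4R,5S,7aS)-1,3,4,5,7-pentamethyl-5-[(1E,3E)-2-methyl-4-phenylbuta-1,3-dien-1-yl]-3a,4,5,7a-tetrahydro-1H-indene-4-carboxylate | CC1=C[C@](C)(/C=C(C)/C=C/c2ccccc2)[C@](C)(C(=O)OCC[Si](C)(C)C)[C@H]2C(C)=C[C@@H](C)[C@H]12 | intermediate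
21 | (1R,3aR,4R,5S,7aS)-1,3,4,5,7-pentamethyl-5-[(1E,3E)-2-methyl-4-phenylbuta-1,3-dien-1-yl]-3a,4,5,7a-tetrahydro-1H-indene-4-carboxylic acid (27-nor-zyggomphic acid B) | CC1=C[C@](C)(/C=C(C)/C=C/c2ccccc2)[C@](C)(C(=O)O)[C@H]2C(C)=C[C@@H](C)[C@H]12 | target

**Step count and risks**

Total step count: 13. Longest linear sequence: 12 steps (steps 1 to 7 and 9 to 13; step 8 is a one-step side branch).

Steps most likely to fail:

Step 10. The tether ketone may compete with the ester for the endo position, which would lead into the cis-fused series, or the keto-enoate may isomerise or degrade before it cyclises. In the fallback the cycloaddition is run at the alcohol oxidation level, so that the ester is the only activating group. Starting from 15, silylation (Et3SiCl, imidazole, DMF) should give the C4 triethylsilyl ether F1. Thermal intramolecular Diels–Alder reaction (PhMe, BHT, 120 °C, sealed tube) should give the trans-fused C3 silyloxy hydrindene F2 as a pair of C3 epimers. Mild acid (AcOH, THF, H2O) should free the C3 alcohol F3, and Dess–Martin oxidation should converge both epimers on 17, where the route is rejoined.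

Step 5. The dienal may react sluggishly, be homologated twice, or lose E geometry on long heating, because product and starting aldehyde differ little in electrophilicity. In the fallback the last trisubstituted alkene is made by cross-coupling. Starting from 7, Corey–Fuchs olefination (CBr4, PPh3, CH2Cl2, 0 °C) should give the 1,1-dibromotriene F4. Trans-selective Suzuki coupling of the less hindered bromide with (E)-styrylboronic acid (Pd2(dba)3, tri(2-furyl)phosphine, aq. Na2CO3, THF) should give the (8Z)-9-bromotetraene F5. Negishi methylation with retention (MeZnCl, Pd(P(t-Bu)3)2, THF) should then give 10, so that 8 and step 6 are bypassed.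

Step 11. Enolisation may be non-regioselective, or the ring-fusion centre C3a next to the ketone may epimerise (trans to cis hydrindanone) before O-triflation. In the fallback the methyl group is brought in as a nucleophile. Starting from 17, MeMgBr with CeCl3 (THF, −78 °C) should add to the ketone only and give the tertiary alcohol F6. Dehydration with the Burgess reagent (PhMe, 50 °C) towards the C2 methylene should give 20, so that steps 11 and 12 are replaced.

**Further compounds**

F1 | step 10 | 2-(trimethylsilyl)ethyl (2E,4RS,6R,7E,9E,11E,13E)-2,6,8,10,12-pentamethyl-14-phenyl-4-(triethylsilyloxy)tetradeca-2,7,9,11,13-pentaenoate | C[Si](C)(C)CCOC(=O)/C(C)=C/C(O[Si](CC)(CC)CC)C[C@@H](C)/C=C(C)/C=C(C)/C=C(C)/C=C/c1ccccc1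
F2 | step 10 | 2-(trimethylsilyl)ethyl (1R,3RS,3aS,4R,5S,7aS)-1,4,5,7-tetramethyl-5-[(1E,3E)-2-methyl-4-phenylbuta-1,3-dien-1-yl]-3-(triethylsilyloxy)-2,3,3a,4,5,7a-hexahydro-1H-indene-4-carboxylate | CC1=C[C@](C)(/C=C(C)/C=C/c2ccccc2)[C@](C)(C(=O)OCC[Si](C)(C)C)[C@H]2C(O[Si](CC)(CC)CC)C[C@@H](C)[C@H]12
F3 | step 10 | 2-(trimethylsilyl)ethyl (1R,3RS,3aS,4R,5S,7aS)-3-hydroxy-1,4,5,7-tetramethyl-5-[(1E,3E)-2-methyl-4-phenylbuta-1,3-dien-1-yl]-2,3,3a,4,5,7a-hexahydro-1H-indene-4-carboxylate | CC1=C[C@](C)(/C=C(C)/C=C/c2ccccc2)[C@](C)(C(=O)OCC[Si](C)(C)C)[C@H]2C(O)C[C@@H](C)[C@H]12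
F4 | step 5 | (3R,4E,6E)-9,9-dibromo-N-methoxy-N,3,5,7-tetramethylnona-4,6,8-trienamide | CON(C)C(=O)C[C@@H](C)/C=C(C)/C=C(C)/C=C(Br)Br
F5 | step 5 | (3R,4E,6E,8Z,10E)-9-bromo-N-methoxy-N,3,5,7-tetramethyl-11-phenylundeca-4,6,8,10-tetraenamide | CON(C)C(=O)C[C@@H](C)/C=C(C)/C=C(C)/C=C(Br)/C=C/c1ccccc1
F6 | step 11 | 2-(trimethylsilyl)ethyl (1R,3RS,3aS,4R,5S,7aS)-3-hydroxy-1,3,4,5,7-pentamethyl-5-[(1E,3E)-2-methyl-4-phenylbuta-1,3-dien-1-yl]-2,3,3a,4,5,7a-hexahydro-1H-indene-4-carboxylate | CC1=C[C@](C)(/C=C(C)/C=C/c2ccccc2)[C@](C)(C(=O)OCC[Si](C)(C)C)[C@H]2C(C)(O)C[C@@H](C)[C@H]12
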